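**Retrosynthetic overview**

1. The strategy rests on the 4-methylfuran-2(5H)-one ring (ring O, carbonyl C1', C2'H, methyl-bearing C3', sp3 C16). It is attached through C16, which carries the ring oxygen and is syn to the C15 carbinol. Cutting C16–C3' and the lactone O–C1' bond gives a (Z)-β-metallated crotonate and a C16 aldehyde with a chelating ether on C15.
2. C15 (S) and the C16 aldehyde come from anti-selective alkenylation of (R)-glyceraldehyde acetonide with the (E)-C13=C14 alkenyl iodide, then PMB protection and glycol cleavage.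
3. The alkenyl iodide comes from larixol: side chain cut to the C13 methyl ketone, then terminal alkyne, then Zr-catalysed methylalumination and iodination.
4. The C18 oxygen is relayed from the 6α-hydroxyl to the peri 4α-methyl by nitrite photolysis. The C8(17) methylene is masked as its epoxide for this, because a free methylene makes C7 allylic and invites β-scission of the C6 alkoxy radical.
5. Ring order: the trans-decalin is taken intact from larixol; a temporary C8 spiro-epoxide is made and removed; the butenolide is the only ring built (key step). The end is C18 oxidation and removal of PMB and TBS.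

Key step: step 17

Remark (numbering): labdane numbers are used for C1–C20 (C17 = exocyclic methylene carbon, C18 = 4α carbon, C19 = 4β-methyl, C20 = 10β-methyl); the chain is C11–C12–C13(CH3)=C14–C15–C16; the lactone atoms are O, C1', C2', C3' and C16.
Remark (assumption): larixol, isolated from larch oleoresin, is taken as a purchasable starting material.
Remark (assumption): peracid attack on C8(17) is taken to be on the α-face; the C8 configuration of the epoxide intermediates is erased when the methylene is regenerated, so either epimer serves.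
Remark (assumption): the γ-hydroxy aldehydes (epoxy aldehyde and target) are written open-chain; ring–chain tautomerism to a 6α,18-lactol would not change the chemistry.

**Route**

Step 1
Reactants: 1 larixol
Product: 2 6α-hydroxy-14,15-dinorlabd-8(17)-en-13-one (C13 methyl ketone)
Conditions: KMnO4, BnEt3NCl, CH2Cl2, 0–5 °C
Reagents that add atoms: none
Why: Permanganate oxidative cleavage of the vinyl carbinol removes C14 and C15 through the α-hydroxy acid and leaves the C13 ketone, while the hindered C8(17) methylene and the equatorial C6 alcohol react more slowly under cold phase-transfer conditions; no ring stereocentre is touched.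

Step 2
Reactants: 2 methyl ketone
Product: 3 8α,17-epoxy-6α-hydroxy-14,15-dinorlabdan-13-one
Conditions: mCPBA, NaHCO3, CH2Cl2, 0 °C
Reagents that add atoms: mCPBA, O=C(OO)c1cccc(Cl)c1
Why: Prilezhaev epoxidation of the only alkene, with the peracid expected on the α-face of C8 away from the axial C10 methyl (spectator centre); the epoxide removes the allylic character of C7 for step 4, and Baeyer–Villiger oxidation of the ketone is far slower under buffered cold conditions.

Step 3
Reactants: 3 epoxy alcohol
Product: 4 6α-nitrite ester of 3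
Conditions: NOCl, pyridine, −20 °C
Reagents that add atoms: nitrosyl chloride, O=NCl
Why: O-Nitrosation of the single hydroxyl (nitrite ester formation) in pyridine, which takes up HCl so that the epoxide is not opened; the configuration at C6 is retained because only the O–H bond reacts.

Step 4
Reactants: 4 nitrite ester
Product: 6 (E)-oxime of 8α,17-epoxy-6α-hydroxy-13-oxo-14,15-dinorlabdan-18-al, via C18-nitroso compound 5 (not isolated)
Conditions: hν (365 nm), PhH, N2, 15 °C; then i-PrOH, 80 °C
Reagents that add atoms: none
Why: Barton nitrite photolysis: the C6 alkoxy radical has its equatorial oxygen 1,3-diequatorial (peri) to the equatorial 4α-methyl, so 1,5-hydrogen transfer through a six-membered transition state takes hydrogen from C18 only (C19 and C20 are out of reach), NO recombination gives the nitroso compound and heating tautomerises it to the oxime; this makes C4 stereogenic with the oxidised carbon α, the ketone does not absorb at 365 nm, and with C8 saturated the C6–C7 scission has no allylic driving force.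

Step 5
Reactants: 6 hydroxy oxime
Product: 7 8α,17-epoxy-6α-hydroxy-13-oxo-14,15-dinorlabdan-18-al
Conditions: TiCl3 (aq.), NH4OAc, THF/H2O, 0 °C → rt
Reagents that add atoms: water, O
Why: Reductive deoximation with buffered titanium(III): the N–O bond is reduced and the imine hydrolyses to the aldehyde, the buffered medium should spare the spiro-epoxide, and C4 is quaternary so the aldehyde cannot epimerise.

Step 6
Reactants: 7 hydroxy aldehyde
Product: 8 8α,17-epoxy-6α,18-dihydroxy-14,15-dinorlabdan-13-one
Conditions: NaBH(OAc)3, PhH, rt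
Reagents that add atoms: none
Why: Chemoselective aldehyde reduction with triacetoxyborohydride, helped by exchange of the neighbouring 6α-hydroxyl onto boron (directed hydride delivery), while the remote methyl ketone and the epoxide are not reduced by this mild reagent.

Step 7
Reactants: 8 epoxy diol
Product: 10 6α,18-dihydroxy-14,15-dinorlabd-8(17)-en-13-one, via 17-iodo-8α-ol iodohydrin 9 (not isolated)
Conditions: NaI, NaOAc, Zn, AcOH/THF, 0 °C → rt
Reagents that add atoms: none
Why: Cornforth deoxygenation: iodide opens the protonated epoxide at the primary C17 and zinc effects reductive β-elimination of the iodohydrin, which returns the C8(17) methylene regiospecifically and removes the temporary C8 centre; ketone and free hydroxyls tolerate the buffered medium.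

Step 8
Reactants: 10 ene diol
Product: 11 18-O-triethylsilyl ether of 10
Conditions: TESCl, imidazole, CH2Cl2, −20 °C
Reagents that add atoms: chlorotriethylsilane, CC[Si](Cl)(CC)CC
Why: Selective silylation of the primary C18 hydroxyl over the more hindered secondary 6α-hydroxyl; TES is chosen so that it is shed together with the acetonide in step 14.

Step 9
Reactants: 11 C18 TES ether
Product: 12 6α-O-TBS 18-O-TES methyl ketone
Conditions: TBSOTf, 2,6-lutidine, CH2Cl2, −78 → 0 °C
Reagents that add atoms: tert-butyldimethylsilyl triflate, CC(C)(C)[Si](C)(C)OS(=O)(=O)C(F)(F)F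
Why: Silyl triflate silylation of the hindered secondary alcohol; 2,6-lutidine at low temperature should not enolise the methyl ketone, and the robust TBS ether lasts until the final step.

Step 10
Reactants: 12 bis-silyl ketone
Product: 14 terminal alkyne (C9 side chain CH2CH2C≡CH; 6α-OTBS; 18-OTES), via C13 enol diethyl phosphate 13 (not isolated)
Conditions: LDA, THF, −78 °C; ClP(O)(OEt)2, −78 °C → rt; LDA (2.3 equiv), −78 °C → rt; H2O
Reagents that add atoms: none
Why: One-pot methyl ketone to alkyne conversion: kinetic deprotonation at the methyl group, O-phosphorylation of the enolate and base-induced elimination of diethyl phosphate give the acetylide, which is protonated on quench; silyl ethers and the isolated alkene are inert to LDA.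

Step 11
Reactants: 14 terminal alkyne
Product: 16 (E)-alkenyl iodide (C9 side chain CH2CH2C(CH3)=CHI), via (E)-alkenyl(dimethyl)alane 15 (not isolated)
Conditions: Me3Al, Cp2ZrCl2 (cat.), CH2Cl2, 0 °C → rt; I2, THF, −30 °C
Reagents that add atoms: trimethylaluminium, C[Al](C)C; iodine, II
Why: Zirconium-catalysed carboalumination (Negishi): methyl and aluminium add syn with aluminium at the terminus, and iodinolysis with retention gives the (E)-C13=C14 iodide; the 1,1-disubstituted C8(17) alkene does not carbometallate under these conditions.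

Step 12
Reactants: 16 (E)-alkenyl iodide; 17 (R)-glyceraldehyde acetonide
Product: 18 (15S,16R)-anti allylic alcohol (C15–OH; C16 and the terminal CH2O carbon as isopropylidene acetal; 6α-OTBS; 18-OTES)
Conditions: CrCl2, NiCl2 (cat.), DMSO, rt
Reagents that add atoms: none
Why: Nozaki–Hiyama–Kishi alkenylation with retention of the E geometry; Felkin–Anh addition to the α-alkoxy aldehyde (dioxolane C–O anti to the incoming nucleophile) should give the anti adduct, which sets C15 as S, and the minor 15-epimer should be separable by chromatography.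

Step 13
Reactants: 18 allylic alcohol
Product: 19 15-O-(4-methoxybenzyl) ether of 18
Conditions: NaH, PMBCl, Bu4NI (cat.), THF/DMF, 0 °C → rt
Reagents that add atoms: 4-methoxybenzyl chloride, COc1ccc(CCl)cc1
Why: Williamson etherification of the only free hydroxyl installs the benzyl-type ether needed for chelation in step 17; C15 is not affected because only the O–H bond reacts.

Step 14
Reactants: 19 PMB ether
Product: 20 triol (15-OPMB; free OH at C16 and at the terminal CH2OH and at C18; 6α-OTBS)
Conditions: PPTS, MeOH, rt → 40 °C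
Reagents that add atoms: none
Why: Acid-catalysed transketalisation removes the terminal acetonide and methanolysis removes the primary TES ether, while the hindered secondary TBS ether and the PMB ether withstand this mild acid; the C18 hydroxyl needs no protection in step 17 and is oxidised directly in step 18.

Step 15
Reactants: 20 triol
Product: 21 (15S)-15-(4-methoxybenzyloxy) C16 aldehyde with free C18-OH and 6α-OTBS (key-step precursor)
Conditions: NaIO4, THF/pH 7 buffer, 0 °C
Reagents that add atoms: none
Why: Periodate (Malaprade) cleavage of the only vicinal diol turns C16 into the aldehyde carbon without touching the isolated C18 hydroxyl; the α-alkoxy β,γ-unsaturated aldehyde is used crude and cold to protect the C15 configuration.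

Step 16
Reactants: 22 ethyl but-2-ynoate
Product: 23 ethyl (Z)-3-iodobut-2-enoate
Conditions: NaI, AcOH, 115 °C
Reagents that add atoms: sodium iodide, [Na+].[I-]
Why: Conjugate hydroiodination of the ynoate: iodide adds at C3 and the allenoate is protonated anti to iodine, which gives the Z isomer with iodine cis to the ester.

Step 17
Reactants: 21 α-PMB-oxy aldehyde; 23 ethyl (Z)-3-iodobut-2-enoate
Product: 26 (15S,16S)-butenolide with 15-OPMB and 6α-OTBS and free C18-OH, via alkenylmagnesium chloride 24 (not isolated), via magnesium alkoxide adduct 25 (not isolated)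
Conditions: 23 (3 equiv), i-PrMgCl·LiCl, THF, −40 °C; add to 21 + MgBr2·OEt2, CH2Cl2, −78 → −20 °C; aq. NH4Cl at −20 °C
Reagents that add atoms: none
Why: Iodine–magnesium exchange on 23 at −40 °C is faster than attack on the ester and gives the (Z)-alkenylmagnesium 24, held in its geometry by coordination of the ester carbonyl to magnesium; this is the known preparation of (Z)-β-magnesiated enoates and their annulation with aldehydes to butenolides. 24 adds to the aldehyde carbon C16 of 21 and forms the C16–C3' bond, and the alkoxide 25, which is cis to the ester across C2'=C3', closes the lactone by 5-exo-trig acyl substitution with loss of ethoxide. The new stereocentre C16 is set by Cram-chelate control: magnesium bridges the aldehyde oxygen and the C15 PMB ether oxygen in a five-membered chelate and the nucleophile enters on the face opposite the C14 alkenyl substituent, which gives the 15,16-syn (16S) product. The step needs chelate over Felkin–Anh selectivity, secured by the benzyl-type ether on C15, pre-complexation with MgBr2·OEt2 and the weakly coordinating CH2Cl2 co-solvent. It also needs the aldehyde to keep its C15 configuration and the butenolide its acidic C16–H, secured by using crude 21 cold and quenching cold; the free C18 hydroxyl consumes one equivalent of 24, hence the excess.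

Step 18
Reactants: 26 butenolide alcohol
Product: 27 C18 aldehyde (15-OPMB; 6α-OTBS)
Conditions: Dess–Martin periodinane, NaHCO3, CH2Cl2, 0 °C → rt
Reagents that add atoms: none
Why: Dess–Martin oxidation of the only free hydroxyl gives the neopentyl aldehyde, which cannot epimerise because C4 is quaternary; the PMB ether, the TBS ether and the butenolide are inert to the buffered periodinane.

Step 19
Reactants: 27 PMB ether aldehyde
Product: 28 15-hydroxy C18 aldehyde (6α-OTBS)
Conditions: DDQ, CH2Cl2/pH 7 buffer, 0 °C
Reagents that add atoms: none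
Why: Oxidative PMB cleavage: electron transfer from the anisyl ring and hydrolysis of the oxocarbenium ion free the C15 hydroxyl without acid, so the allylic C15–O bond does not ionise; limited DDQ at 0 °C should leave the allylic alcohol unoxidised.

Step 20
Reactants: 28 TBS ether
Product: 29 target CNP0113661.1
Conditions: HF·pyridine, pyridine, THF, 0 °C → rt
Reagents that add atoms: none
Why: Acidic fluoride desilylation of the hindered secondary TBS ether; basic fluoride is avoided because the butenolide C16–H is acidic, and no stereocentre is changed.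

**Compound list**

1 | larixol, (13S)-labda-8(17),14-diene-6α,13-diol | C=C1C[C@H](O)[C@@H]2[C@](C)(CCCC2(C)C)[C@H]1CC[C@](C)(O)C=C | starting material
2 | 6α-hydroxy-14,15-dinorlabd-8(17)-en-13-one | C=C1C[C@H](O)[C@@H]2[C@](C)(CCCC2(C)C)[C@H]1CCC(C)=O | intermediate
3 | 8α,17-epoxy-6α-hydroxy-14,15-dinorlabdan-13-one | C1O[C@@]12C[C@H](O)[C@@H]3[C@](C)(CCCC3(C)C)[C@H]2CCC(C)=O | intermediate
4 | 6α-nitrite ester of 3 | C1O[C@@]12C[C@H](ON=O)[C@@H]3[C@](C)(CCCC3(C)C)[C@H]2CCC(C)=O | intermediate
5 | 8α,17-epoxy-6α-hydroxy-18-nitroso-14,15-dinorlabdan-13-one (collects as its dimer) | C1O[C@@]12C[C@H](O)[C@@H]3[C@](C)(CCC[C@@]3(C)CN=O)[C@H]2CCC(C)=O | intermediate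
6 | (E)-oxime of 8α,17-epoxy-6α-hydroxy-13-oxo-14,15-dinorlabdan-18-al | C1O[C@@]12C[C@H](O)[C@@H]3[C@](C)(CCC[C@@]3(C)/C=N/O)[C@H]2CCC(C)=O | intermediate
7 | 8α,17-epoxy-6α-hydroxy-13-oxo-14,15-dinorlabdan-18-al | C1O[C@@]12C[C@H](O)[C@@H]3[C@](C)(CCC[C@@]3(C)C=O)[C@H]2CCC(C)=O | intermediate
8 | 8α,17-epoxy-6α,18-dihydroxy-14,15-dinorlabdan-13-one | C1O[C@@]12C[C@H](O)[C@@H]3[C@](C)(CCC[C@@]3(C)CO)[C@H]2CCC(C)=O | intermediate
9 | 6α,8α,18-trihydroxy-17-iodo-14,15-dinorlabdan-13-one (iodohydrin) | IC[C@@]1(O)C[C@H](O)[C@@H]2[C@](C)(CCC[C@@]2(C)CO)[C@H]1CCC(C)=O | intermediate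
10 | 6α,18-dihydroxy-14,15-dinorlabd-8(17)-en-13-one | C=C1C[C@H](O)[C@@H]2[C@](C)(CCC[C@@]2(C)CO)[C@H]1CCC(C)=O | intermediate
11 | 18-O-TES ether of 10 | C=C1C[C@H](O)[C@@H]2[C@](C)(CCC[C@@]2(C)CO[Si](CC)(CC)CC)[C@H]1CCC(C)=O | intermediate
12 | 6α-O-TBS 18-O-TES methyl ketone | C=C1C[C@H](O[Si](C)(C)C(C)(C)C)[C@@H]2[C@](C)(CCC[C@@]2(C)CO[Si](CC)(CC)CC)[C@H]1CCC(C)=O | intermediate
13 | C13 enol diethyl phosphate of 12 (terminal enol) | C=C1C[C@H](O[Si](C)(C)C(C)(C)C)[C@@H]2[C@](C)(CCC[C@@]2(C)CO[Si](CC)(CC)CC)[C@H]1CCC(=C)OP(=O)(OCC)OCC | intermediate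
14 | terminal alkyne, side chain CH2CH2C≡CH | C=C1C[C@H](O[Si](C)(C)C(C)(C)C)[C@@H]2[C@](C)(CCC[C@@]2(C)CO[Si](CC)(CC)CC)[C@H]1CCC#C | intermediate
15 | (E)-alkenyl(dimethyl)alane, side chain CH2CH2C(CH3)=CH–AlMe2 | C=C1C[C@H](O[Si](C)(C)C(C)(C)C)[C@@H]2[C@](C)(CCC[C@@]2(C)CO[Si](CC)(CC)CC)[C@H]1CC/C(C)=C/[Al](C)C | intermediate
16 | (E)-alkenyl iodide, side chain CH2CH2C(CH3)=CHI | C=C1C[C@H](O[Si](C)(C)C(C)(C)C)[C@@H]2[C@](C)(CCC[C@@]2(C)CO[Si](CC)(CC)CC)[C@H]1CC/C(C)=C/I | intermediate
17 | (R)-glyceraldehyde acetonide | CC1(C)OC[C@H](C=O)O1 | starting material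
18 | (15S,16R)-anti allylic alcohol with dioxolane, 6α-OTBS, 18-OTES | C=C1C[C@H](O[Si](C)(C)C(C)(C)C)[C@@H]2[C@](C)(CCC[C@@]2(C)CO[Si](CC)(CC)CC)[C@H]1CC/C(C)=C/[C@H](O)[C@H]1COC(C)(C)O1 | intermediate
19 | 15-O-PMB ether of 18 | C=C1C[C@H](O[Si](C)(C)C(C)(C)C)[C@@H]2[C@](C)(CCC[C@@]2(C)CO[Si](CC)(CC)CC)[C@H]1CC/C(C)=C/[C@H](OCc1ccc(OC)cc1)[C@H]1COC(C)(C)O1 | intermediate
20 | triol: 15-OPMB, free 16-OH, terminal CH2OH and 18-OH, 6α-OTBS | C=C1C[C@H](O[Si](C)(C)C(C)(C)C)[C@@H]2[C@](C)(CCC[C@@]2(C)CO)[C@H]1CC/C(C)=C/[C@H](OCc1ccc(OC)cc1)[C@H](O)CO | intermediate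
21 | (15S)-15-PMB-oxy C16 aldehyde, 18-OH free, 6α-OTBS | C=C1C[C@H](O[Si](C)(C)C(C)(C)C)[C@@H]2[C@](C)(CCC[C@@]2(C)CO)[C@H]1CC/C(C)=C/[C@H](OCc1ccc(OC)cc1)C=O | intermediate
22 | ethyl but-2-ynoate | CC#CC(=O)OCC | starting material
23 | ethyl (Z)-3-iodobut-2-enoate | CCOC(=O)/C=C(/C)I | intermediate
24 | ethyl (Z)-3-(chloromagnesio)but-2-enoate | CCOC(=O)/C=C(/C)[Mg]Cl | intermediate
25 | (15S,16S)-(Z)-γ-hydroxy enoate adduct, present as its magnesium alkoxide (drawn protonated) | C=C1C[C@H](O[Si](C)(C)C(C)(C)C)[C@@H]2[C@](C)(CCC[C@@]2(C)CO)[C@H]1CC/C(C)=C/[C@H](OCc1ccc(OC)cc1)[C@@H](O)/C(C)=C\C(=O)OCC | intermediate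
26 | (15S,16S)-butenolide, 15-OPMB, 6α-OTBS, 18-OH | C=C1C[C@H](O[Si](C)(C)C(C)(C)C)[C@@H]2[C@](C)(CCC[C@@]2(C)CO)[C@H]1CC/C(C)=C/[C@H](OCc1ccc(OC)cc1)[C@H]1OC(=O)C=C1C | intermediate
27 | C18 aldehyde, 15-OPMB, 6α-OTBS | C=C1C[C@H](O[Si](C)(C)C(C)(C)C)[C@@H]2[C@](C)(CCC[C@@]2(C)C=O)[C@H]1CC/C(C)=C/[C@H](OCc1ccc(OC)cc1)[C@H]1OC(=O)C=C1C | intermediate
28 | 15-hydroxy C18 aldehyde, 6α-OTBS | C=C1C[C@H](O[Si](C)(C)C(C)(C)C)[C@@H]2[C@](C)(CCC[C@@]2(C)C=O)[C@H]1CC/C(C)=C/[C@H](O)[C@H]1OC(=O)C=C1C | intermediate
29 | CNP0113661.1 | C=C1C[C@H](O)[C@@H]2[C@](C)(CCC[C@@]2(C)C=O)[C@H]1CC/C(C)=C/[C@H](O)[C@H]1OC(=O)C=C1C | target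

**Step count**

Total: 20 steps. Longest linear sequence: 19 steps (steps 1–15 and 17–20; step 16 is a one-step side branch).

**Steps most likely to fail**

Step 17. The internally coordinated alkenylmagnesium is a weak Lewis acid, so chelate control over C16 may be eroded by open-chain (Felkin–Anh) addition. The aldehyde may also lose its C15 configuration, or isomerise into conjugation, before it is trapped. The fallback sets out from 21 and returns at 26, and sets C16 under catalyst control in a separate step. Zinc alkynylation of 21 with methyl propiolate (Me2Zn, ProPhenol ligand of the sense that leads to 16S, toluene, 0 °C) would give the (15S,16S)-γ-hydroxy ynoate F1. Syn conjugate addition of Me2CuLi (THF, −78 °C) then places the C3' methyl cis to hydrogen, so the carbinol and the ester are cis and the lactone closes to 26.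

Step 4. The C6 alkoxy radical may partition between hydrogen transfer from C18 and disproportionation or C–C scission. The nitroso dimer may also tautomerise incompletely, leaving material that step 5 cannot hydrolyse cleanly beside the epoxide. The fallback sets out from 4 and returns at 10, and changes the fate of the C18 radical. Irradiation of 4 under a stream of oxygen (365 nm, PhH) traps the radical as the peroxyl radical, which combines with NO and rearranges to the C18 nitrate ester F2. Zinc in acetic acid with sodium iodide then reduces the nitrate to the alcohol and deoxygenates the epoxide in the same operation. This bypasses 6, 7 and 8.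

Step 12. Facial selectivity in the addition to the glyceraldehyde acetonide may be poor, giving much of the 15-epimer. The fallback sets out from 16 and returns at 18, and sets C15 by reduction instead of addition. Iodine–lithium exchange on 16 (t-BuLi, Et2O, −78 °C) and acylation with the Weinreb amide F3 would give the (E)-enone F4. F3 is prepared from purchasable methyl (R)-2,2-dimethyl-1,3-dioxolane-4-carboxylate with MeNHOMe·HCl and i-PrMgCl. Chelation-controlled 1,2-reduction of F4 with Zn(BH4)2 (Et2O, −30 °C) should then give the anti alcohol 18.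

**Further compounds**

F1 | step 17 | (15S,16S)-γ-hydroxy ynoate (methyl ester), 15-OPMB, 6α-OTBS, 18-OH | C=C1C[C@H](O[Si](C)(C)C(C)(C)C)[C@@H]2[C@](C)(CCC[C@@]2(C)CO)[C@H]1CC/C(C)=C/[C@H](OCc1ccc(OC)cc1)[C@@H](O)C#CC(=O)OC
F2 | step 4 | 8α,17-epoxy-6α-hydroxy-13-oxo-14,15-dinorlabdan-18-yl nitrate | C1O[C@@]12C[C@H](O)[C@@H]3[C@](C)(CCC[C@@]3(C)CO[N+](=O)[O-])[C@H]2CCC(C)=O
F3 | step 12 | (R)-N-methoxy-N,2,2-trimethyl-1,3-dioxolane-4-carboxamide | CON(C)C(=O)[C@H]1COC(C)(C)O1
F4 | step 12 | (E)-enone, C15 ketone joined to the (R)-dioxolane, 6α-OTBS, 18-OTES | C=C1C[C@H](O[Si](C)(C)C(C)(C)C)[C@@H]2[C@](C)(CCC[C@@]2(C)CO[Si](CC)(CC)CC)[C@H]1CC/C(C)=C/C(=O)[C@H]1COC(C)(C)O1
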